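Follow one substrate molecule through the flask and ask its chance of being target at 20 h. If that chance grows in step with c(reagent in the second phase), the percentage ignores the substrate charge, so we divide each run's last reading by its reagent charge.

| flask | substrate | reagent in the second phase | remark | time | volume of the second phase over the first |
|---|---|---|---|---|---|
| Saturday's | 20 mM | 56 mM | run made earlier |  |  |
| Sunday's | 20 mM | 88 mM | run made earlier |  |  |
| Monday's | 30 mM | 40 mM | run made earlier |  |  |
| flask | 20 mM | 40.0 mM |  | 20 h | 2.0 |

- Saturday's (time / h: target / %): 1.50: 0; 3.00: 2; 6.00: 4; 10.0: 10; 20.0: 14
- Sunday's (time / h: target / %): 2.00: 2; 5.00: 3; 10.0: 10; 15.0: 22; 20.0: 23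
- Monday's (time / h: target / %): 4.00: 2; 8.00: 5; 12.0: 8; 15.0: 8; 20.0: 13

(each reading ± 1.5 percentage points)

- in the second phase: reagent in the second phase; everything else is in the first
- charges count per volume of the first phase; a concentration in a rate is the amount of a species over the volume of its own phase; every rate counts per litre of the first phase
- the analysis behind the earlier runs scatters by 1.5 percentage points, standard deviation
- the earlier runs hold the two phases in the same ratio of volumes as the flask asked about

- west: doubling the transfer coefficient of the reagent in the second phase, all else as stated
- north-east: doubling the amount of reagent in the second phase, all else as stated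

- amount of target at 20 h, in percent of the substrate charged
- the change that raises the amount of target at 20 h, in percent of the substrate charged most ("none" if none brings more than 2 percentage points) (west / north-east / none)
- amount of target at 20 h, in percent of the substrate charged, after west

Saturday gives 2.50 L mol⁻¹, Sunday 2.61 L mol⁻¹ and Monday 3.25 L mol⁻¹. Each carries the scatter of 1.5 percentage points in its reading. Their mean, 2.79 L mol⁻¹, is our reagent yield, the chance per unit of reagent charged.

On the flask's 40.0 mM, Saturday's value sets our lower mark at 10.0 %. Monday's value sets our upper mark at 13.0 %. The mean tightens this to 11.2 %, our own figure. Read in step with the charge, doubling the reagent adds an estimated 11.2 %. No run varied the transfer, so we have no estimate for west, and we pick north-east as the one of the two changes that the runs have tried.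

The forecast gives 10.5 %, inside our marks, names north-east, gives 11.5 % after west, and holds that “the chemistry in the first phase is slow and controls the rate, not transfer”.

The flask gives 13.0 %, and 15.9 % after west. The best change is north-east, worth 7.6 points against 2.9 points for west.

    substrate + target → side product (k = 0.950 L mol⁻¹ h⁻¹)
    2 reagent in the reaction phase → self-condensation product (k = 3.50 L mol⁻¹ h⁻¹)
    reagent in the reaction phase ⇌ reagent in the second phase, rate k3*([reagent in the reaction phase] - [reagent in the second phase]/K3) per volume of the first phase (partition coefficient = 0.760, kL = 0.0670 h⁻¹)
    reagent in the reaction phase + target → over-reacted product (k = 0.460 L mol⁻¹ h⁻¹)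
    substrate + reagent in the reaction phase → target (k = 1.30 L mol⁻¹ h⁻¹)

The flask's own reagent yield is 3.25 L mol⁻¹, above our mean and close to Monday's reading. Of the things taken away from this flask, the largest single effect comes from the slowness of the transfer of reagent in the second phase to reagent in the reaction phase. With that slowness removed, this flask gives 19.0 % against 13.0 %. That gain is 6.9 % of what is missing, so the transfer is not the main reason.

For the flask left until 30 h, our mean yield stretched in step with time gives 16.7 %. The computed flask gives 17.4 %.

All runs were generated by integration with constants of no real substance; noise was put on by code.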